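## Structural features

The target, 1-(5-hydroxy-7-methoxy-2,2-dimethyl-2H-chromen-6-yl)-3-phenylpropane-1,3-dione, is a benzene ring (ring A) fused through C4a–C8a to a 2H-pyran (ring B). In ring B, O1 carries the gem-dimethyl carbon C2, and the C3=C4 double bond is conjugated with ring A. Ring A is a phloroglucinol unit with three differentiated oxygens: O1 inside the pyran, a free hydroxyl on C5 and a methyl ether on C7. The 3-oxo-3-phenylpropanoyl chain sits on C6 between the C5 and C7 oxygens, and only C8 bears hydrogen. There is no stereocentre and no double bond of free geometry, so no stereocentres stand next to each other and the molecule is achiral. The fragile groups are the ortho-hydroxyaryl 1,3-diketone (cyclodehydration to a flavone with acid or heat, retro-Claisen cleavage with hydroxide), the electron-rich C3=C4 bond (acid, oxidants) and the free phenol. The real difficulty is regiochemical: C4 must be attached at the ring carbon between the pyran oxygen and the C5 hydroxyl, not at C8, and the acyl chain must end between OH and OMe. The key step exploits the C4a–C4 bond lying ortho to the C8a–O1 bond, with quaternary C2 on O1. This is the pattern an aryl 1,1-dimethylpropargyl ether produces on heating. One point needs to be stated precisely: in the acetophenone precursor both carbons ortho to the ether oxygen lie between two oxygens. The required migration terminus is therefore C3 (between the chelated hydroxyl and the ether oxygen), and the one to avoid is C5 (between the ether oxygen and OMe).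

## Logic of the disconnections

**12 to 8 and 9.** The bond cut is the one between the methylene carbon of the diketone and the benzoyl carbonyl carbon of 12. This is the retron of a crossed Claisen condensation with the methyl ketone of 8 as nucleophile and the non-enolisable ester 9 as electrophile. Cutting here removes seven carbons and the only really fragile function in one stroke. It also places the diketone after the thermal step, which an ortho-hydroxy diketone would be unlikely to survive without closing to a flavone. The demand on the forward step is base stoichiometry: phenol, methyl ketone and product diketone are all acidic, so at least three equivalents of a non-nucleophilic lithium amide are needed. The reaction runs through 10 and rests at 11, which must be released by a cold, dilute acid quench.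

**8 to 4.** The bonds cut are C4a–C4 and O1–C2 of the pyran ring. Retrosynthetically the ring opens to 7, hydrogen returns to oxygen to give 6, the ring dearomatises to 5, and the reverse (3,3) shift re-forms the ether of 4. The cut is made here because both bonds collapse onto a single O–C bond of a monocyclic ether, so the forward step is a reagent-free isomerisation. The acetyl group passes through as a spectator and also supplies the chelate that directs the shift. The gain is the loss of one ring and of all regiochemical ambiguity about the pyran oxygen. The demand is twofold selectivity in the forward cascade: migration to C3 and not C5, and closure through the oxygen freed by the shift and not the chelated one. The chelated hydroxyl of 4 must therefore stay unprotected, and no change to the precursor is needed beyond that.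

**4 to 1 and 2.** The bond cut is the ether bond between the 4-oxygen and the quaternary propargylic carbon. It is cut because 1 already holds the three oxygens in the required differentiated form (one methylated, one chelated, one free) and the acetyl group in its final position, and 2 supplies all five carbons of the future C2–C3–C4 unit with its methyl groups. Both fragments are commercial. The demand is chemoselective O-alkylation of the unchelated hydroxyl (through 3) by a hindered tertiary electrophile, without C-alkylation of the electron-rich ring.

## Other disconnections considered

**Alternative 1:** The cut is made in ring A of the ketal-masked diketone A1, at the C5–O bond and at the bond from C6 to the side-chain carbonyl. It leads back to the ortho-silylaryl triflate A2 and the carboxylic acid A3.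
- **Forward key step:** CsF would release the 5,6-aryne A4 from A2. The carboxylate of A3 should add through oxygen at C5, the aryne carbon remote from the C7 methoxy group. The aryl anion left at C6 should then take the acyl group from the aryl ester by intramolecular transfer, giving A1. Mild acid would then unmask 12.
- **In favour:** The position of the acyl group follows from the polarisation of an alkoxy-substituted aryne. The whole side chain arrives in one convergent, near-neutral step, so the base-heavy Claisen condensation on a free phenol is avoided. On that point it is the better design.
- **Against:** A2 already contains the complete chromene, so the pyran ring must be built first and a vicinal silyl/triflate pair then installed. A3 must be prepared. A4 could also react with its own styrene-like C3=C4 bond. The final ketal hydrolysis exposes the chromene alkene and a flavone-prone hydroxy diketone to aqueous acid.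
- **Comparison:** On structure it solves acyl placement, which the chosen plan obtains for nothing from 1, and leaves the pyran regiochemistry unsolved. On mechanism it is polar and mild, equal or better in temperature, but with more competing channels. On step economy it is clearly longer than three steps.

**Alternative 2:** The cut removes ring A altogether (C5–C6, C7–C8, C4a–C5, with C8–C8a made in the rearrangement). The chromanone A5 is taken back to the diazoketone A6 and methoxyethyne A7.
- **Forward key step:** Irradiation of A6 should cause Wolff rearrangement to the vinylketene A8, with the pyranone vinyl carbon migrating to form C8–C8a. A7 should add (2+2) with its CH carbon on the ketene carbonyl carbon, forming C5–C6 and C7–C8. Warming should open the four-membered ring (4π) and close the resulting dienylketene (6π) at C4a–C5, and tautomerisation gives the phenol A5.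
- **In favour:** The 1,3-relationship of the C5 hydroxyl and the C7 methoxy group is dictated by the mechanism. In control of the oxygenation pattern it is the equal of the chosen plan, and like the chosen plan it is an all-pericyclic cascade.
- **Against:** It constructs a benzene ring that can be bought fully oxygenated. A6 needs several steps and is a diazo compound. A7 is volatile and unstable. A5 lacks the C6 acyl group and the C3=C4 double bond, and its C4 carbonyl must be reduced and eliminated. C6 acylation would have to compete with C8.
- **Comparison:** On structure it answers a question that does not arise here and postpones the two that do. On mechanism it is equally elegant but needs light and diazo handling. On step economy it is far behind.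

**Alternative 3:** The cut is at O1–C8a and C4a–C4, with O1–C2 made in the closing event. The methoxymethyl-protected chromene A9 goes back to the ortho-silylaryl triflate A10 and 3-methylbut-2-enal A11.
- **Forward key step:** CsF would release the aryne A12 from A10. The carbonyl oxygen of A11 should add at the aryne carbon remote from the methoxymethoxy group (future C8a), and the aryl anion at the future C4a should close onto the carbonyl carbon. The four-membered ring should then open and an oxa-6π closure forms O1–C2, giving A9.
- **In favour:** It should run near room temperature, which is better than 140 °C. Its regiochemistry rests on the inductive bias of an alkoxy aryne and not on a hydrogen-bond chelate, arguably a firmer control element. It ends in the same oxa-6π closure as the chosen route, so on that event the two are equal.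
- **Against:** A10 needs several steps. A9 has no C6 acyl group, so a C6-selective acylation (competing with C8), acidic removal of the methoxymethyl group next to the chromene alkene and the Claisen condensation all remain. The enal can also enolise or react through its C=C bond.
- **Comparison:** On structure it builds the pyran but gives up the acetyl group that 1 supplies in place. On mechanism it is milder. On step economy it is much longer.

Key step: step 2

Remark: the target has no stereocentre and should exist largely as the chelated enol of the 1,3-diketone; it is named and drawn as the diketone. Conjugate bases formed stoichiometrically in the flask are numbered as intermediates.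

## Route

Step 1
Reactants: 1 2',4'-dihydroxy-6'-methoxyacetophenone; 2 3-chloro-3-methylbut-1-yne
Product: 4 1-[2-hydroxy-6-methoxy-4-(2-methylbut-3-yn-2-yloxy)phenyl]ethanone, via potassium phenoxide 3 (not isolated)
Conditions: K2CO3, KI (cat.), CuI (cat.), acetone, 55 °C
Reagents that add atoms: none
Why: Copper-assisted Williamson-type O-propargylation: the 4-hydroxyl, para to the acetyl group, is the more acidic and the only unchelated phenol, so carbonate deprotonates it selectively while the 2-hydroxyl stays locked in its hydrogen bond to the ketone. The tertiary chloride should ionise through a copper acetylide and be captured at oxygen, and at 55 °C the ether should not yet rearrange.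

Step 2
Reactants: 4 1-[2-hydroxy-6-methoxy-4-(2-methylbut-3-yn-2-yloxy)phenyl]ethanone
Product: 8 1-(5-hydroxy-7-methoxy-2,2-dimethyl-2H-chromen-6-yl)ethanone, via allenyl dienone 5 (not isolated), via allenyl phenol 6 (not isolated), via ortho-quinone methide 7 (not isolated)
Conditions: xylenes, 140 °C, N2
Reagents that add atoms: none
Why: Heating 4 should start an aromatic propargyl Claisen rearrangement: a concerted (3,3) shift breaks the O–CMe2 bond and joins the alkyne terminus to acetophenone C3, the future C4a–C4 bond, giving dienone 5. Tautomerisation restores the benzene ring as allenyl phenol 6, a 1,5-hydrogen shift from the freed 4-hydroxyl to the central allene carbon gives the Z-configured ortho-quinone methide 7 with the vinyl group cis to the carbonyl, and a thermally allowed disrotatory oxa-6π electrocyclisation of this oxatriene closes the six-membered pyran ring by re-forming O1–C2. The closest known reaction type is the thermal conversion of aryl 1,1-dimethylpropargyl ethers into 2,2-dimethyl-2H-chromenes, well established for chelated ortho-hydroxyacetophenones. The gem-dimethyl group lowers the barrier of the first shift, and the net change is an isomerisation with no reagent that could touch the acetyl group. No stereocentre results, because the sp3 carbon of 5 is lost on enolisation and C2 carries two methyl groups. Two selectivities are needed: migration to C3 (between the chelated hydroxyl and the ether oxygen) and not to C5 (next to OMe), and ring closure through the 4-oxygen and not the 2-oxygen. Both are secured by the hydrogen-bonded chelate of the 2-hydroxyl with the acetyl carbonyl, which favours the Kekulé form with double-bond character in C3–C4 and ties up the 2-hydroxyl proton, so that only the 4-hydroxyl delivers hydrogen and closes the ring, leaving the chelate intact in 8.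

Step 3
Reactants: 8 1-(5-hydroxy-7-methoxy-2,2-dimethyl-2H-chromen-6-yl)ethanone; 9 methyl benzoate
Product: 12 1-(5-hydroxy-7-methoxy-2,2-dimethyl-2H-chromen-6-yl)-3-phenylpropane-1,3-dione, via dilithium enolate 10 (not isolated), via dilithium diketonate 11 (not isolated)
Conditions: LiN(SiMe3)2 (4 equiv), THF, −78 to 0 °C; 9, −78 °C to rt; 1 M HCl, 0 °C
Reagents that add atoms: none
Why: Crossed Claisen condensation: the amide base removes the phenolic and one methyl-ketone proton to give 10, whose enolate carbon adds to the non-enolisable ester 9; loss of methoxide and deprotonation to the stabilised diketonate 11 drive the equilibrium. A cold dilute acid quench should release 12 as its chelated enol without the heat or acid strength needed for cyclodehydration to a flavone or for protonation of the chromene alkene.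

## Compound list

1 | 2',4'-dihydroxy-6'-methoxyacetophenone, i.e. 1-(2,4-dihydroxy-6-methoxyphenyl)ethanone | COc1cc(O)cc(O)c1C(C)=O | starting material
2 | 3-chloro-3-methylbut-1-yne | CC(C)(Cl)C#C | starting material
3 | potassium 4-acetyl-3-hydroxy-5-methoxyphenolate (not isolated) | [K+].COc1cc([O-])cc(O)c1C(C)=O | intermediate
4 | 1-[2-hydroxy-6-methoxy-4-(2-methylbut-3-yn-2-yloxy)phenyl]ethanone | COc1cc(OC(C)(C)C#C)cc(O)c1C(C)=O | intermediate
5 | 4-acetyl-5-hydroxy-3-methoxy-6-(3-methylbuta-1,2-dien-1-yl)cyclohexa-2,4-dien-1-one (racemic at C6, not isolated) | COC1=CC(=O)C(C=C=C(C)C)C(O)=C1C(C)=O | intermediate
6 | 1-[2,4-dihydroxy-6-methoxy-3-(3-methylbuta-1,2-dien-1-yl)phenyl]ethanone (not isolated) | COc1cc(O)c(C=C=C(C)C)c(O)c1C(C)=O | intermediate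
7 | (6Z)-4-acetyl-5-hydroxy-3-methoxy-6-(3-methylbut-2-en-1-ylidene)cyclohexa-2,4-dien-1-one (not isolated) | COC1=CC(=O)/C(=C\C=C(C)C)C(O)=C1C(C)=O | intermediate
8 | 1-(5-hydroxy-7-methoxy-2,2-dimethyl-2H-chromen-6-yl)ethanone | COc1cc2OC(C)(C)C=Cc2c(O)c1C(C)=O | intermediate
9 | methyl benzoate | COC(=O)c1ccccc1 | starting material
10 | dilithium 7-methoxy-2,2-dimethyl-6-(1-oxidoethenyl)-2H-chromen-5-olate (not isolated) | [Li+].[Li+].COc1cc2OC(C)(C)C=Cc2c([O-])c1C([O-])=C | intermediate
11 | dilithium salt of 12, 5-phenolate and Z-enolate of the diketone (not isolated) | [Li+].[Li+].COc1cc2OC(C)(C)C=Cc2c([O-])c1C(=O)/C=C(\[O-])c1ccccc1 | intermediate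
12 | 1-(5-hydroxy-7-methoxy-2,2-dimethyl-2H-chromen-6-yl)-3-phenylpropane-1,3-dione (achiral) | COc1cc2OC(C)(C)C=Cc2c(O)c1C(=O)CC(=O)c1ccccc1 | target

## Step count and risks

Total step count: 3. Longest linear sequence: 3 steps (1 to 4 to 8 to 12). The route has only three steps, so all three are assessed.

**Step 2 (key step).** The most likely failure is incomplete site selectivity in the (3,3) shift, with part of the material migrating to C5. The chelate is an electronic bias and not a blocking group, and the methoxy group also activates C5. A second risk is oligomerisation of the electron-rich chromene on long heating. The fallback sets out from 1 and comes back at 8. Compound 1 is heated with 3-methylbut-2-enal A11 and catalytic ethylenediammonium diacetate in xylenes (or in pyridine at 120 °C). Knoevenagel-type attack by ring carbon C3, the most nucleophilic position because it lies between two free hydroxyls, followed by loss of water should give the same quinone methide 7, which closes to 8. This replaces the sigmatropic shift by a polar C–C bond formation with a different origin of site selectivity, and it also bypasses 4. It makes no compound outside the compound list (F0).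

**Step 1.** The most likely failure is slow capture of the hindered tertiary electrophile, so that elimination of HCl from 2 or C-alkylation of the electron-rich ring competes with O-alkylation. Alkylation of the chelated hydroxyl is less likely. The fallback sets out from 1 and comes back at 4. 2-Methylbut-3-yn-2-ol is converted in the flask (trifluoroacetic anhydride, DBU, MeCN, 0 °C) into 2-methylbut-3-yn-2-yl 2,2,2-trifluoroacetate F1, which is coupled with 1 using DBU and catalytic CuCl2·2H2O at 0 °C. The electrophile changes from a halide ionised in a hot heterogeneous carbonate medium to an activated ester captured through a copper-bound propargyl cation in homogeneous solution at 0 °C. Elimination, C-alkylation and premature rearrangement should all be slower there, and the key step is kept.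

**Step 3.** The most likely failure is incomplete C-acylation: the enolate of 10 is flanked by two ortho substituents and twisted out of conjugation, so addition to the ester may be slower than proton exchange. A quench that is too warm or too acidic could also start cyclodehydration to the flavone. The fallback sets out from 8 and comes back at 12 by a Baker–Venkataraman sequence. The 5-hydroxyl is benzoylated (benzoyl chloride, K2CO3, acetone) to 6-acetyl-7-methoxy-2,2-dimethyl-2H-chromen-5-yl benzoate F2. KOtBu in THF (or KOH in pyridine) then transfers the benzoyl group from oxygen to the methyl-ketone enolate through a six-membered transition state, and a cold mildly acidic quench gives 12. The C–C bond is then formed intramolecularly and no longer depends on the rate of an intermolecular addition.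

## Further compounds

F0 | step 2 | none | none
F1 | step 1 | 2-methylbut-3-yn-2-yl 2,2,2-trifluoroacetate | CC(C)(OC(=O)C(F)(F)F)C#C
F2 | step 3 | 6-acetyl-7-methoxy-2,2-dimethyl-2H-chromen-5-yl benzoate | COc1cc2OC(C)(C)C=Cc2c(OC(=O)c2ccccc2)c1C(C)=O
A1 | alternative 1 | 1-(5-hydroxy-7-methoxy-2,2-dimethyl-2H-chromen-6-yl)-2-(2-phenyl-1,3-dioxolan-2-yl)ethanone | COc1cc2OC(C)(C)C=Cc2c(O)c1C(=O)CC1(OCCO1)c1ccccc1
A2 | alternative 1 | 7-methoxy-2,2-dimethyl-6-(trimethylsilyl)-2H-chromen-5-yl trifluoromethanesulfonate | COc1cc2OC(C)(C)C=Cc2c(OS(=O)(=O)C(F)(F)F)c1[Si](C)(C)C
A3 | alternative 1 | 2-(2-phenyl-1,3-dioxolan-2-yl)acetic acid | OC(=O)CC1(OCCO1)c1ccccc1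
A4 | alternative 1 | 5,6-didehydro-7-methoxy-2,2-dimethyl-2H-chromene (the 5,6-aryne) | COC1=CC2=C(C=CC(C)(C)O2)C#C1
A5 | alternative 2 | 5-hydroxy-7-methoxy-2,2-dimethylchroman-4-one | COc1cc(O)c2C(=O)CC(C)(C)Oc2c1
A6 | alternative 2 | 6-(2-diazoacetyl)-2,2-dimethyl-2,3-dihydro-4H-pyran-4-one | CC1(C)CC(=O)C=C(O1)C(=O)C=[N+]=[N-]
A7 | alternative 2 | methoxyethyne | COC#C
A8 | alternative 2 | 2,2-dimethyl-6-(2-oxoethenyl)-2,3-dihydro-4H-pyran-4-one (vinylketene) | CC1(C)CC(=O)C=C(O1)C=C=O
A9 | alternative 3 | 7-methoxy-5-(methoxymethoxy)-2,2-dimethyl-2H-chromene | COCOc1cc(OC)cc2OC(C)(C)C=Cc12
A10 | alternative 3 | 5-methoxy-3-(methoxymethoxy)-2-(trimethylsilyl)phenyl trifluoromethanesulfonate | COCOc1cc(OC)cc(OS(=O)(=O)C(F)(F)F)c1[Si](C)(C)C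
A11 | alternative 3 | 3-methylbut-2-enal | CC(C)=CC=O
A12 | alternative 3 | 1,2-didehydro-5-methoxy-3-(methoxymethoxy)benzene (aryne) | COCOC1=CC(OC)=CC#C1
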